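# Shimalactone B: a convergent route through a pyrone Diels–Alder/CO2-extrusion on an enantiopure cyclobutene

## The problem

Atoms are numbered along the backbone from C1 (terminal methyl of the butenyl group) to C21, with the ring oxygen as O17; each methyl branch is named by the carbon that bears it.

Shimalactone B (34) is made of two bicyclic halves that meet at the E-configured trisubstituted alkene C13=C14. The west half is a cyclobutane (C5, C6, C11, C12) cis-fused along C6–C11 to a cyclohexa-1,3-diene, with the C1–C4 tiglyl carbinol on C5. The east half is a 2-oxabicyclo[2.2.1]heptane-3,5-dione in which a γ-lactone and a cyclopentanone share C15, C16 and C19. Nine stereocentres must be set; four are quaternary (C5, C11, C15, C19), and C15 and C19 are bonded to each other. Within each half the centres can relay. C5 can decide the face on which the six-membered ring is fused (C6, C11) and on which C12 is substituted. C16 can decide C15 and C19 when the bicycle closes, and C21 is under thermodynamic control. C4 sits beside a quaternary carbon whose three carbon substituents differ little in size, so it needs reagent control. The two halves are separated by the planar C13=C14 unit and cannot control each other, so each must be a single enantiomer and the union must preserve configuration and alkene geometry. Sensitive groups are the cyclohexadiene (oxidation, acid, reversible 6π opening on heating), cyclobutene intermediates (4π opening, easy when a carbonyl sits on a ring sp3 carbon), the C4 allylic alcohol beside the strained ring, and the east β-acyloxy ketone, which can expel the C16 carboxylate through the C21 enolate. The feature that opens a short route to the west half is the diene C7=C8–C9=C10, with methyls on C7 and C9 and sp3 termini C6 and C11 that are adjacent cyclobutane atoms. This is what remains when 4,6-dimethylpyran-2-one adds across the C6=C11 bond of a cyclobutene and the adduct loses CO2.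

## Retrosynthesis

**Union, C12–C13.** After removal of the C4 silyl ether (34 from 33), the sp3–sp2 bond C12–C13 is cut, giving the west redox-active ester 17 and the east (E)-alkenyl iodide 32. The neighbouring cuts are worse: C13=C14 would need an olefination between two carbons that both sit on quaternary centres, and C14–C15 would create the quaternary C15 in the coupling. The cut gives two halves of similar size that carry no stereochemical information for each other. The forward reaction, a nickel-catalysed decarboxylative alkenylation, must capture a cyclobutyl radical flanked by two quaternary carbons on the face anti to the C5 side chain and the C11 methyl, and must keep the iodide geometry.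

**West bicycle, C6–C7 and C10–C11.** Ester 17 comes from acid 16 and methyl ester 15 by functional-group changes. In 15 the bonds C6–C7 and C10–C11 are cut, with CO2 restored between C7 and C10; this leads to cyclobutene 12 and pyrone 13 by way of the bridged lactone 14. The alternatives build the four-membered ring last, by [2+2] addition to an arene or by electrocyclisation of a tetraene. Both are fast but leave absolute configuration and the placement of the C5 and C12 substituents uncontrolled. Cutting the six-membered ring instead removes one ring and two stereocentres and leaves a monocyclic cyclobutene whose C5 centre is already in place to direct the addition. The forward step must be regioselective (methyl-bearing pyrone carbon to C6), face-selective (anti to the C5 side chain) and selective for the strained alkene over the tiglyl alkene. It must also run below the temperature at which the cyclobutene opens.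

**Side chain, C3–C4.** Silyl ether 12 is the protected form of allylic alcohol 11, which is cut at C3–C4 into aldehyde 7 and the alkenyl unit of but-2-yne (8). Carrying the side chain through the cyclobutene-forming step would require a tetrasubstituted chiral alkene as 2π partner. Adding it afterwards to a neopentyl aldehyde is simpler and lets a chiral ligand set C4. The precursor is four carbons and one stereocentre simpler. The forward reaction must give the E alkene (syn-hydrometalation of 8 does this) and add to the Re face of 7 under reagent control, cold enough to spare the labile 3-formylcyclobutene.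

**Cyclobutene, C5–C6 and C11–C12.** Aldehyde 7 is reached from trans diester 3 through acid 4, hydroxy acid 5 and hydroxy ester 6; the sequence distinguishes the two esters only by the hindrance of quaternary C5. Diester 3 is cut at C5–C6 and C11–C12 into propyne (1) and dimethyl mesaconate (2). A polar [2+2] of an ynamine or a photochemical [2+2] would give the same ring, but the first leaves nitrogen on C6 and both give racemates. A metal-catalysed [2+2] with a chiral ligand gives the ring, the trans relationship (from the E alkene) and the absolute configuration at once from two bulk chemicals. The forward reaction must join the alkyne CH to the methyl-bearing alkene carbon and must accept a trisubstituted alkene.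

**East fragment.** Iodide 32 derives from stannane 31 and this from alkyne 30; the alkyne is the masked iodoalkene and tolerates acid. In 30 the bond C15–C19 between the two quaternary carbons is cut, giving β-keto lactone 29 with a tertiary propargylic silyl ether at C15. Closures at C16–C21 (aldol) or C19–C20 (Claisen) were set aside because they require the vicinal quaternary pair to be built beforehand in an open chain. Opening the lactone (O17–C18) gives imide 28, and the C16–C21 aldol cut gives β-keto imide 21 and aldehyde 26. Imide 21 comes from the propanoyl oxazolidinone 18 and propanoyl chloride (19) through enolate 20. Aldehyde 26 comes from ester 25, alcohol 24, methyl pyruvate (22) and propynylmagnesium bromide (23). The precursors are acyclic, and 26 can be racemic because C15 becomes planar in the ring closure. The forward reactions must set C16 in the aldol (through boron enolate 27) and close the cation on C19 with the C15 methyl over the lactone bridge.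

## Roads not taken

Alternative 1: The cut is in the east half, at C16–C21 and O17–C18. A hindered base would convert the ethyl ketone of the open-chain keto ester aldehyde A2 into its C21 enolate, which adds to the C16 aldehyde and closes the cyclopentanone. The alkoxide, when cis to the ester, then acylates and closes the γ-lactone, giving the east core A1 with an (E)-propenyl group on C15.
- Merits: two rings and two bonds form in one operation; lactonisation selects the correct C16 epimer, since the other can return by retro-aldol; C21 settles thermodynamically. Here it is better than the east route chosen, which needs separate lactonisation and ring-closure steps.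
- Weak points: the hard element, the C15–C19 bond with correct relative configuration, must already exist in A2, where no ring helps to control it. A2 is a non-enolisable β-keto ester beside an α-quaternary aldehyde and is prone to retro-Claisen cleavage under base. A1 ends in a propenyl group with no handle at C13 for the union.
- Comparison: the chosen plan forms C15–C19 inside an existing ring (29 to 30) and carries an alkyne that becomes iodide 32. Alternative 1 does not address the west half, where the main difficulty lies.

Alternative 2: The cut is the west ring fusion seen from the other side, C5–C6 and C11–C12, with the four-membered ring formed last. Irradiation of dimethyl mesaconate (2) in mesitylene A4 would add the alkene across one methyl-substituted ring bond of the arene through a singlet exciplex. This would give diester A3, the whole west bicycle, in one step.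
- Merits: in step economy it is clearly better than the chosen plan, which needs eight steps to reach the same ring system in 15. The methyl pattern of A4 maps correctly onto C7, C9 and C11.
- Weak points: nothing controls absolute configuration, so A3 would be racemic and need resolution. The alkene can add in two orientations. The excited alkene isomerises between E and Z, which scrambles the C5/C12 relationship. Meta addition and secondary photoreactions of the diene limit conversion. A3 still needs its esters told apart and C4 set on a molecule that already contains the sensitive diene.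
- Comparison: the chosen plan pays with steps for regiochemistry fixed by a ground-state cycloaddition, absolute configuration from a catalyst, and a C5 centre that directs the ring fusion.

Alternative 3: The cut is C19–C20 in the east half. A strong hindered amide base would convert γ-lactone A6, which carries an acyl imidazole on the C16 side chain, into its C19 enolate. Attack on C20, directly or through the derived ketene, closes the cyclopentanone and gives the east core A5 with C14 as a p-methoxybenzyl ether.
- Merits: C15 and C16 are fixed on a monocyclic lactone before ring closure, so no face selection at a cation is involved. On this point it is safer than the chosen east closure. The acylation is intramolecular and geometrically well defined.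
- Weak points: the product is a non-enolisable β-keto lactone, so the Claisen step has no final deprotonation to drive it and can revert. The base can also remove the C21 proton. A6 needs its own stereoselective synthesis. A5 carries C14 as a protected alcohol, so deprotection, oxidation, homologation to an alkyne under base and hydrometalation would follow on a base-sensitive β-acyloxy ketone.
- Comparison: the chosen plan sets against the safer C15 a shorter sequence and a propynyl group carried through the ring closure. Like Alternative 1, it leaves the west half open.

Key step: step 8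

Remark on the chemistry: aldehyde 26 is used as the racemate, so 28 and 29 are mixtures of C15 epimers that converge in step 17, where C15 becomes planar; lactone 14 is drawn with one of its two possible bridge orientations, which is lost with CO2.

## Route

Step 1
Reactants: 1 propyne; 2 dimethyl mesaconate
Product: 3 dimethyl (1S,2S)-1,3-dimethylcyclobut-3-ene-1,2-dicarboxylate
Conditions: CoBr2 (10 mol%), (S,S)-2,4-bis(diphenylphosphino)pentane (12 mol%), Zn, NaB[3,5-(CF3)2C6H3]4, propyne (3 equiv), CH2Cl2, 25 °C, sealed vessel
Reagents that add atoms: none
Why: Proposed new method: cationic monovalent cobalt with a chiral bisphosphine should couple alkyne and alkene oxidatively to a cobaltacyclopentene, with cobalt on the methyl-bearing alkyne carbon and on the secondary ester carbon C12, so that the small alkyne CH bonds to the crowded C5 and reductive elimination closes C11–C12. The E geometry of 2 is carried into the trans diester, and the ligand enantiomer is chosen to give (1S,2S). The closest known reaction type is the cobalt-catalysed enantioselective [2+2] cycloaddition of alkynes with acrylates, which has not been shown for a trisubstituted butenedioate.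

Step 2
Reactants: 3 dimethyl (1S,2S)-1,3-dimethylcyclobut-3-ene-1,2-dicarboxylate
Product: 4 (1S,4S)-4-(methoxycarbonyl)-2,4-dimethylcyclobut-2-ene-1-carboxylic acid
Conditions: LiOH·H2O (1.05 equiv), THF/H2O, 0 °C; then 1 M HCl
Reagents that add atoms: lithium hydroxide, [Li+].[OH-]
Why: Saponification should occur at the ester on the tertiary carbon C12, since the ester on quaternary C5 is shielded. At 0 °C acyl attack by hydroxide is expected to outrun removal of the allylic C12 proton, so no epimerisation or double-bond migration is expected.

Step 3
Reactants: 4 (1S,4S)-4-(methoxycarbonyl)-2,4-dimethylcyclobut-2-ene-1-carboxylic acid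
Product: 5 (1S,4S)-4-(hydroxymethyl)-2,4-dimethylcyclobut-2-ene-1-carboxylic acid
Conditions: LiBHEt3 (3.2 equiv), THF, −20 → 0 °C; aq. HCl
Reagents that add atoms: none
Why: Hydride reduction of an ester in the presence of a carboxylate: the first equivalent deprotonates the acid, whose lithium salt is inert, and the small, strongly nucleophilic hydride reduces the hindered C5 ester to the neopentyl alcohol. The trans arrangement prevents lactonisation.

Step 4
Reactants: 5 (1S,4S)-4-(hydroxymethyl)-2,4-dimethylcyclobut-2-ene-1-carboxylic acid
Product: 6 methyl (1S,4S)-4-(hydroxymethyl)-2,4-dimethylcyclobut-2-ene-1-carboxylate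
Conditions: Me3SiCHN2, MeOH/toluene, 0 °C
Reagents that add atoms: trimethylsilyldiazomethane, C[Si](C)(C)C=[N+]=[N-]
Why: Methyl esterification by a diazoalkane under neutral conditions; it esterifies only the acid and leaves the base-sensitive allylic C12 proton untouched.

Step 5
Reactants: 6 methyl (1S,4S)-4-(hydroxymethyl)-2,4-dimethylcyclobut-2-ene-1-carboxylate
Product: 7 methyl (1S,4S)-4-formyl-2,4-dimethylcyclobut-2-ene-1-carboxylate
Conditions: Dess–Martin periodinane, NaHCO3, CH2Cl2, 0 °C; used at once
Reagents that add atoms: none
Why: Dess–Martin oxidation of a primary alcohol under buffered conditions; the aldehyde carbon is attached to a quaternary centre and cannot epimerise. Because a formyl group on the ring sp3 carbon lowers the barrier to 4π opening, 7 is kept cold and not stored.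

Step 6
Reactants: 7 methyl (1S,4S)-4-formyl-2,4-dimethylcyclobut-2-ene-1-carboxylate; 8 but-2-yne
Product: 11 methyl (1S,4S)-4-[(1R,2E)-1-hydroxy-2-methylbut-2-en-1-yl]-2,4-dimethylcyclobut-2-ene-1-carboxylate, via (E)-but-2-en-2-ylzirconocene chloride 9 (not isolated), via (E)-but-2-en-2-yl(methyl)zinc 10 (not isolated)
Conditions: Cp2Zr(H)Cl, 8, CH2Cl2, 25 °C; Me2Zn, toluene, −65 °C; (+)-3-exo-morpholinoisoborneol (10 mol%), then 7, −30 → 0 °C; aq. NH4Cl
Reagents that add atoms: none
Why: Syn-hydrozirconation of the alkyne fixes the E (tiglyl) geometry, and zirconium-to-zinc transmetalation followed by amino-alcohol-catalysed alkenylzinc addition forms C3–C4 without touching the ester. C4 is set by the ligand, which should direct Re-face addition to give 4R; the three carbon substituents on C5 are expected to exert little opposing bias.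

Step 7
Reactants: 11 methyl (1S,4S)-4-[(1R,2E)-1-hydroxy-2-methylbut-2-en-1-yl]-2,4-dimethylcyclobut-2-ene-1-carboxylate
Product: 12 methyl (1S,4S)-4-[(1R,2E)-1-(tert-butyldimethylsilyloxy)-2-methylbut-2-en-1-yl]-2,4-dimethylcyclobut-2-ene-1-carboxylate
Conditions: t-BuMe2SiOTf, 2,6-lutidine, CH2Cl2, −78 → 0 °C
Reagents that add atoms: tert-butyldimethylsilyl trifluoromethanesulfonate, CC(C)(C)[Si](C)(C)OS(=O)(=O)C(F)(F)F
Why: Silylation of a hindered secondary alcohol with a silyl triflate; the bulky silyl ether protects the ionisable allylic alcohol and enlarges the C5 substituent that is to shield one face of the ring.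

Step 8
Reactants: 12 methyl (1S,4S)-4-[(1R,2E)-1-(tert-butyldimethylsilyloxy)-2-methylbut-2-en-1-yl]-2,4-dimethylcyclobut-2-ene-1-carboxylate; 13 4,6-dimethyl-2H-pyran-2-one
Product: 15 methyl 7-[(1R,2E)-1-(tert-butyldimethylsilyloxy)-2-methylbut-2-en-1-yl]-1,3,5,7-tetramethylbicyclo[4.2.0]octa-2,4-diene-8-carboxylate (cis-fused; six-membered ring on the face of the C5 methyl and the C12 ester), via bridged lactone cycloadduct 14 (not isolated)
Conditions: 13 (5 equiv), CH2Cl2, 10 kbar, 30 °C; then toluene, 70 °C (−CO2)
Reagents that add atoms: none
Why: Proposed new method: the pyrone acts as a 4π diene across its C3 and C6 positions and the strained C6=C11 bond of 12 as the 2π partner; the strongly negative activation volume lets the addition run at 10 kbar near room temperature, below the temperature at which 12 would ring-open, and lactone 14 then loses CO2 on gentle warming by an irreversible retro-[4+2] reaction. The closest known reaction type is the Diels–Alder reaction of 2-pyrones with strained or activated alkenes followed by CO2 extrusion to cyclohexa-1,3-dienes, which has not been shown for a trisubstituted cyclobutene. The six-membered ring is closed by a [4+2] annulation that is suprafacial on both partners (bonds C6–C7 and C10–C11), so the ring fusion must be cis, and the diene C7=C8–C9=C10 appears when CO2 leaves. The new stereocentres C6 and C11 are controlled by quaternary C5: the diene should add to the face that carries the C5 methyl, anti to the branched silyloxyalkyl chain, because the methyl-bearing pyrone terminus has to bond right next to C5. The step needs the methyl-bearing pyrone C6 to bond to the hydrogen-bearing alkene carbon; this orientation avoids two adjacent fully substituted centres in the transition state and matches an asynchronous addition in which the less substituted, more nucleophilic alkene carbon attacks the pyrone position next to oxygen. Chemoselectivity rests on strain, since the unstrained tiglyl alkene is not expected to react with the pyrone. Any wrong-face adduct could be corrected on heating by disrotatory 6π opening to the cyclooctatriene and re-closure to the less congested diastereomer 15.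

Step 9
Reactants: 15 west bicyclooctadiene methyl ester
Product: 16 7-[(1R,2E)-1-(tert-butyldimethylsilyloxy)-2-methylbut-2-en-1-yl]-1,3,5,7-tetramethylbicyclo[4.2.0]octa-2,4-diene-8-carboxylic acid
Conditions: n-PrSLi, HMPA, 25 °C; then cold dilute HCl
Reagents that add atoms: none
Why: Nucleophilic (SN2) demethylation of a methyl ester by thiolate; attack is at the methyl group, so the hindrance of the acyl carbon between two quaternary centres does not matter. The conditions are mild enough for the diene and the silyl ether.

Step 10
Reactants: 16 west bicyclooctadiene carboxylic acid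
Product: 17 1,3-dioxoisoindolin-2-yl ester of acid 16 (redox-active ester)
Conditions: N-hydroxyphthalimide, i-PrN=C=N-i-Pr, DMAP (cat.), CH2Cl2, 25 °C
Reagents that add atoms: N-hydroxyphthalimide, O=C1c2ccccc2C(=O)N1O
Why: Carbodiimide esterification to the N-acyloxyphthalimide; no stereocentre is affected, and the C12 centre will in any case be renewed in step 20.

Step 11
Reactants: 18 (R)-4-benzyl-3-propanoyl-1,3-oxazolidin-2-one; 19 propanoyl chloride
Product: 21 (R)-4-benzyl-3-[(S)-2-methyl-3-oxopentanoyl]-1,3-oxazolidin-2-one, via lithium (Z)-enolate 20 (not isolated)
Conditions: LiN(i-Pr)2, THF, −78 °C; then 19, −78 °C; aq. NH4Cl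
Reagents that add atoms: none
Why: Claisen-type C-acylation of the chelated Z-enolate on the face opposite the benzyl group sets the C19 methyl centre (S). Allylic strain keeps the product from enolising, so the centre should survive.

Step 12
Reactants: 22 methyl pyruvate; 23 prop-1-yn-1-ylmagnesium bromide
Product: 24 methyl 2-hydroxy-2-methylpent-3-ynoate (racemic)
Conditions: THF, −78 °C; aq. NH4Cl
Reagents that add atoms: none
Why: Grignard addition to the ketone carbonyl, which is far more electrophilic than the ester at −78 °C. The new centre (C15) need not be controlled because it is ionised in step 17.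

Step 13
Reactants: 24 methyl 2-hydroxy-2-methylpent-3-ynoate
Product: 25 methyl 2-methyl-2-(triethylsilyloxy)pent-3-ynoate (racemic)
Conditions: Et3SiOTf, 2,6-lutidine, CH2Cl2, 0 °C
Reagents that add atoms: triethylsilyl trifluoromethanesulfonate, CC[Si](CC)(CC)OS(=O)(=O)C(F)(F)F
Why: Silylation of a tertiary alcohol with a silyl triflate; the silyl ether masks the alcohol for the reduction and aldol steps and later serves as the leaving group.

Step 14
Reactants: 25 methyl 2-methyl-2-(triethylsilyloxy)pent-3-ynoate
Product: 26 2-methyl-2-(triethylsilyloxy)pent-3-ynal (racemic)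
Conditions: i-Bu2AlH, CH2Cl2, −78 °C; aq. sodium potassium tartrate
Reagents that add atoms: none
Why: Half-reduction of an α-silyloxy ester; the tetrahedral aluminium hemiacetal of a hindered α-oxygenated ester is stable at −78 °C and releases the aldehyde only on work-up.

Step 15
Reactants: 21 (R)-4-benzyl-3-[(S)-2-methyl-3-oxopentanoyl]-1,3-oxazolidin-2-one; 26 2-methyl-2-(triethylsilyloxy)pent-3-ynal (2 equiv)
Product: 28 (4R)-4-benzyl-3-[(2S,4R,5S,6RS)-5-hydroxy-2,4,6-trimethyl-3-oxo-6-(triethylsilyloxy)non-7-ynoyl]-1,3-oxazolidin-2-one, via dicyclohexylboron (E)-enolate 27 (not isolated)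
Conditions: (c-C6H11)2BCl, EtNMe2, Et2O, 0 °C; then 26, −78 → −20 °C; MeOH, pH 7 buffer, H2O2, 0 °C
Reagents that add atoms: none
Why: Evans β-keto imide anti aldol: the E boron enolate of the ethyl ketone reacts through a chair transition state whose face is fixed by the C19 methyl centre, giving the anti,anti adduct with C16 (S) and C21 (R) as required. Excess racemic aldehyde lets the better-matched enantiomer react, and both C15 epimers are usable.

Step 16
Reactants: 28 aldol adduct
Product: 29 (5R,6S)-3,5-dimethyl-6-[(2RS)-2-(triethylsilyloxy)pent-3-yn-2-yl]oxane-2,4-dione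
Conditions: K2CO3, MeOH, 0 → 25 °C; then aq. HCl to pH 3
Reagents that add atoms: none
Why: Base-induced lactonisation: the C16 alkoxide acylates on the imide carbonyl and releases the auxiliary. The product is held as its stabilised β-keto lactone enolate, which protects C21 from deprotonation; C19 becomes labile, which is of no consequence.

Step 17
Reactants: 29 β-keto lactone
Product: 30 (1S,4S,6R,7S)-4,6,7-trimethyl-7-(prop-1-yn-1-yl)-2-oxabicyclo[2.2.1]heptane-3,5-dione
Conditions: TfOH (10 mol%), CH2Cl2, −40 → 0 °C
Reagents that add atoms: none
Why: Acid-catalysed propargylic substitution (SN1): the tertiary propargylic silyl ether ionises and the enol carbon C19 of the β-keto lactone attacks the cation, closing the cyclopentanone and γ-lactone rings at once; O-alkylation is reversible. C19 is fixed by the bridge; at C15 the methyl should lie over the unsubstituted lactone bridge and the slimmer alkynyl group over the C21–H side. C21 (methyl endo) is already in its thermodynamically preferred configuration.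

Step 18
Reactants: 30 alkyne bicycle
Product: 31 (1S,4S,6R,7S)-4,6,7-trimethyl-7-[(E)-2-(tributylstannyl)prop-1-en-1-yl]-2-oxabicyclo[2.2.1]heptane-3,5-dione
Conditions: n-Bu3SnH, PdCl2(PPh3)2 (5 mol%), THF, 0 → 25 °C
Reagents that add atoms: tributyltin hydride, CCCC[SnH](CCCC)CCCC
Why: Palladium-catalysed syn-hydrostannation of an internal alkyne; tin should go to the alkyne carbon remote from quaternary C15, which gives the E alkenylstannane. Ketone and lactone are tolerated.

Step 19
Reactants: 31 alkenylstannane
Product: 32 (1S,4S,6R,7S)-7-[(E)-2-iodoprop-1-en-1-yl]-4,6,7-trimethyl-2-oxabicyclo[2.2.1]heptane-3,5-dione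
Conditions: I2, CH2Cl2, 0 °C
Reagents that add atoms: iodine, II
Why: Iododestannylation proceeds with retention of alkene geometry and is much faster than iodination of the ketone.

Step 20
Reactants: 17 west redox-active ester; 32 east (E)-alkenyl iodide
Product: 33 C4 tert-butyldimethylsilyl ether of shimalactone B
Conditions: NiCl2·6H2O (20 mol%), 2,2′-bipyridine (20 mol%), AgNO3 (0.3 equiv), LiCl, DMF, Mg anode/reticulated vitreous carbon cathode, constant current, 25 °C
Reagents that add atoms: none
Why: Nickel-electrocatalytic decarboxylative alkenylation: reduction of the redox-active ester releases CO2 and the C12 radical, which is captured by the alkenyl–nickel species formed from the iodide, with retention of alkene geometry. The radical is flanked by C5 (chain above, methyl below) and C11 (methyl above, ring carbon C10 below), so the bond should form on the lower face, which gives the required C12 configuration. Ketone, lactone, diene and silyl ether are compatible with these mild reductive conditions.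

Step 21
Reactants: 33 silyl ether of shimalactone B
Product: 34 shimalactone B
Conditions: HF·pyridine, pyridine, THF, 0 → 25 °C
Reagents that add atoms: none
Why: Fluoride-mediated desilylation under buffered, non-basic conditions, chosen so that the C21 enolate is never formed; this avoids epimerisation at C21, loss of the C16 carboxylate and ionisation of the C4 allylic alcohol.

## Compound list

1 | propyne | CC#C | starting material
2 | dimethyl mesaconate | COC(=O)/C=C(\C)C(=O)OC | starting material
3 | dimethyl (1S,2S)-1,3-dimethylcyclobut-3-ene-1,2-dicarboxylate | COC(=O)[C@@]1(C)C=C(C)[C@@H]1C(=O)OC | intermediate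
4 | (1S,4S)-4-(methoxycarbonyl)-2,4-dimethylcyclobut-2-ene-1-carboxylic acid | COC(=O)[C@@]1(C)C=C(C)[C@@H]1C(=O)O | intermediate
5 | (1S,4S)-4-(hydroxymethyl)-2,4-dimethylcyclobut-2-ene-1-carboxylic acid | OC[C@@]1(C)C=C(C)[C@@H]1C(=O)O | intermediate
6 | methyl (1S,4S)-4-(hydroxymethyl)-2,4-dimethylcyclobut-2-ene-1-carboxylate | OC[C@@]1(C)C=C(C)[C@@H]1C(=O)OC | intermediate
7 | methyl (1S,4S)-4-formyl-2,4-dimethylcyclobut-2-ene-1-carboxylate | O=C[C@@]1(C)C=C(C)[C@@H]1C(=O)OC | intermediate
8 | but-2-yne | CC#CC | starting material
9 | (E)-but-2-en-2-ylzirconocene chloride (formed in situ) | C/C=C(\C)[Zr](Cl)(C1C=CC=C1)C1C=CC=C1 | intermediate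
10 | (E)-but-2-en-2-yl(methyl)zinc (formed in situ) | C/C=C(\C)[Zn]C | intermediate
11 | methyl (1S,4S)-4-[(1R,2E)-1-hydroxy-2-methylbut-2-en-1-yl]-2,4-dimethylcyclobut-2-ene-1-carboxylate | C/C=C(\C)[C@@H](O)[C@@]1(C)C=C(C)[C@@H]1C(=O)OC | intermediate
12 | methyl (1S,4S)-4-[(1R,2E)-1-(tert-butyldimethylsilyloxy)-2-methylbut-2-en-1-yl]-2,4-dimethylcyclobut-2-ene-1-carboxylate | C/C=C(\C)[C@@H](O[Si](C)(C)C(C)(C)C)[C@@]1(C)C=C(C)[C@@H]1C(=O)OC | intermediate
13 | 4,6-dimethyl-2H-pyran-2-one | Cc1cc(C)oc(=O)c1 | starting material
14 | bridged lactone cycloadduct of 12 and 13 (2-oxabicyclo[2.2.2]octenone fused to the cyclobutane at C6–C11; formed in situ) | C/C=C(\C)[C@@H](O[Si](C)(C)C(C)(C)C)[C@@]1(C)[C@@H]2[C@]3(C)C=C(C)[C@@H](C(=O)O3)[C@]2(C)[C@@H]1C(=O)OC | intermediate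
15 | methyl 7-[(1R,2E)-1-(tert-butyldimethylsilyloxy)-2-methylbut-2-en-1-yl]-1,3,5,7-tetramethylbicyclo[4.2.0]octa-2,4-diene-8-carboxylate (cis-fused west bicycle) | C/C=C(\C)[C@@H](O[Si](C)(C)C(C)(C)C)[C@@]1(C)[C@@H]2C(C)=CC(C)=C[C@]2(C)[C@@H]1C(=O)OC | intermediate
16 | carboxylic acid corresponding to 15 | C/C=C(\C)[C@@H](O[Si](C)(C)C(C)(C)C)[C@@]1(C)[C@@H]2C(C)=CC(C)=C[C@]2(C)[C@@H]1C(=O)O | intermediate
17 | 1,3-dioxoisoindolin-2-yl ester of 16 | C/C=C(\C)[C@@H](O[Si](C)(C)C(C)(C)C)[C@@]1(C)[C@@H]2C(C)=CC(C)=C[C@]2(C)[C@@H]1C(=O)ON1C(=O)c2ccccc2C1=O | intermediate
18 | (R)-4-benzyl-3-propanoyl-1,3-oxazolidin-2-one | CCC(=O)N1[C@H](Cc2ccccc2)COC1=O | starting material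
19 | propanoyl chloride | CCC(=O)Cl | starting material
20 | lithium (Z)-enolate of 18 (formed in situ) | C/C=C(\O[Li])N1[C@H](Cc2ccccc2)COC1=O | intermediate
21 | (R)-4-benzyl-3-[(S)-2-methyl-3-oxopentanoyl]-1,3-oxazolidin-2-one | CCC(=O)[C@H](C)C(=O)N1[C@H](Cc2ccccc2)COC1=O | intermediate
22 | methyl pyruvate | CC(=O)C(=O)OC | starting material
23 | prop-1-yn-1-ylmagnesium bromide | CC#C[Mg]Br | starting material
24 | methyl 2-hydroxy-2-methylpent-3-ynoate (racemic) | CC#CC(C)(O)C(=O)OC | intermediate
25 | methyl 2-methyl-2-(triethylsilyloxy)pent-3-ynoate (racemic) | CC#CC(C)(O[Si](CC)(CC)CC)C(=O)OC | intermediate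
26 | 2-methyl-2-(triethylsilyloxy)pent-3-ynal (racemic) | CC#CC(C)(O[Si](CC)(CC)CC)C=O | intermediate
27 | dicyclohexylboron (E)-enolate of 21 (formed in situ) | C/C=C(/OB(C1CCCCC1)C1CCCCC1)[C@H](C)C(=O)N1[C@H](Cc2ccccc2)COC1=O | intermediate
28 | (4R)-4-benzyl-3-[(2S,4R,5S,6RS)-5-hydroxy-2,4,6-trimethyl-3-oxo-6-(triethylsilyloxy)non-7-ynoyl]-1,3-oxazolidin-2-one (both C15 epimers) | CC#CC(C)(O[Si](CC)(CC)CC)[C@@H](O)[C@@H](C)C(=O)[C@H](C)C(=O)N1[C@H](Cc2ccccc2)COC1=O | intermediate
29 | (5R,6S)-3,5-dimethyl-6-[(2RS)-2-(triethylsilyloxy)pent-3-yn-2-yl]oxane-2,4-dione (keto form drawn; C3 labile) | CC#CC(C)(O[Si](CC)(CC)CC)[C@H]1OC(=O)C(C)C(=O)[C@@H]1C | intermediate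
30 | (1S,4S,6R,7S)-4,6,7-trimethyl-7-(prop-1-yn-1-yl)-2-oxabicyclo[2.2.1]heptane-3,5-dione | CC#C[C@]1(C)[C@H]2OC(=O)[C@]1(C)C(=O)[C@@H]2C | intermediate
31 | (1S,4S,6R,7S)-4,6,7-trimethyl-7-[(E)-2-(tributylstannyl)prop-1-en-1-yl]-2-oxabicyclo[2.2.1]heptane-3,5-dione | CCCC[Sn](CCCC)(CCCC)/C(C)=C/[C@]1(C)[C@H]2OC(=O)[C@]1(C)C(=O)[C@@H]2C | intermediate
32 | (1S,4S,6R,7S)-7-[(E)-2-iodoprop-1-en-1-yl]-4,6,7-trimethyl-2-oxabicyclo[2.2.1]heptane-3,5-dione | I/C(C)=C/[C@]1(C)[C@H]2OC(=O)[C@]1(C)C(=O)[C@@H]2C | intermediate
33 | C4 tert-butyldimethylsilyl ether of shimalactone B | C/C=C(\C)[C@@H](O[Si](C)(C)C(C)(C)C)[C@@]1(C)[C@@H]2C(C)=CC(C)=C[C@]2(C)[C@@H]1/C(C)=C/[C@]1(C)[C@H]2OC(=O)[C@]1(C)C(=O)[C@@H]2C | intermediate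
34 | shimalactone B | C/C=C(\C)[C@@H](O)[C@@]1(C)[C@@H]2C(C)=CC(C)=C[C@]2(C)[C@@H]1/C(C)=C/[C@]1(C)[C@H]2OC(=O)[C@]1(C)C(=O)[C@@H]2C | target

## Step count, longest linear sequence and least certain steps

Total: 21 steps. Longest linear sequence: 12 steps (steps 1–10, 20 and 21); the east fragment takes 8 steps (12–19) plus step 11 for imide 21.

**Step 8 (key step; proposed new method).** The most likely failure is insufficient reactivity of the hindered, electronically unbiased cyclobutene toward a weakly electron-poor pyrone even at 10 kbar, so that pyrone self-reaction or slow decomposition of 12 takes over. A second risk is incomplete facial discrimination. The fallback keeps the same two bonds but uses a diene of established reactivity toward strained and unactivated alkenes. It sets out from 12 and returns at 15. Commercial 2,4-dimethylthiophene F1 is oxidised with dimethyldioxirane at low temperature to 2,4-dimethylthiophene 1,1-dioxide F2, a non-aromatic diene sulfone. Its known [4+2] addition to alkenes at or below room temperature would give the sulfone-bridged adduct F3, which loses SO2 by cheletropic extrusion without heating to give 15. The same steric arguments fix regiochemistry and face, and no thermal step is needed.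

**Step 1 (proposed new method).** The most likely failures are reluctance of the trisubstituted diester to enter the oxidative cyclisation, so that propyne cyclotrimerises instead, and reversed regiochemistry with the two methyl-bearing carbons adjacent. The fallback uses known polar chemistry, sets out from 2 and returns at 4. A thermal Ficini [2+2] of N,N-diethylprop-1-yn-1-amine F4 with 2 fixes the regiochemistry by polarity: the nucleophilic methyl-bearing alkyne carbon adds to the CH terminus of 2. This gives the racemic aminocyclobutene diester F5. Hydroboration of the enamine with 9-borabicyclo[3.3.1]nonane and elimination of the aminoborane converts C6–N into C6–H and gives racemic 3. Saponification as in step 2 gives racemic 4, which is resolved by crystallisation of its 1-phenylethylammonium salt F6 (amine enantiomer chosen by screening) and liberated with acid.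

**Step 20.** The most likely failures are poor facial discrimination at the planar C12 radical, and capture by nickel that is too slow for so hindered a radical, so that reduction or β-scission toward the diene competes. The fallback forms no bond at C12 and keeps the configuration set in the cyclobutene; it sets out from 15 and returns at 33.
- Half-reduction of 15 with i-Bu2AlH gives aldehyde F7, and Ohira–Bestmann homologation gives alkyne F8.
- Negishi carboalumination (Me3Al, Cp2ZrCl2) and iodination give the west (E)-alkenyl iodide F9.
- Iodine–lithium exchange (t-BuLi) and addition to methyl pyruvate (22) give hydroxy ester F10.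
- F10 is then carried through the operations of steps 13–17: silyl ether F11, aldehyde F12, aldol adduct F13 with 21, and lactone F14.
- Acid-induced closure of the tertiary allylic cation on C19 gives 33. The tertiary C15 ether should ionise well before the neopentyl C4 silyl ether.

**Step 17.** The most likely failures are diversion of the propargylic cation to elimination (enyne), allenyl products or persistent O-alkylation, and insufficient face selection at C15. The fallback changes the cation from propargylic to allylic by moving the hydrometalation ahead of the ring closure; it sets out from 28 and returns at 32. Hydrostannation of 28 as in step 18 gives stannane F15, iodination gives iodide F16, and lactonisation as in step 16 gives iodo lactone F17. Acid then generates a tertiary allyl cation whose closure on the enol carbon C19 gives 32 directly. The alkenyl group presents only its C14–H toward C21, so the methyl group should again take the lactone side.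

## Further compounds

F1 | step 8 | 2,4-dimethylthiophene | Cc1cc(C)cs1
F2 | step 8 | 2,4-dimethylthiophene 1,1-dioxide | CC1=CC(C)=CS1(=O)=O
F3 | step 8 | sulfone-bridged cycloadduct of 12 and F2 (7-thiabicyclo[2.2.1]heptene 7,7-dioxide fused to the cyclobutane) | C/C=C(\C)[C@@H](O[Si](C)(C)C(C)(C)C)[C@@]1(C)[C@@H]2[C@]3(C)C=C(C)[C@@H](S3(=O)=O)[C@]2(C)[C@@H]1C(=O)OC
F4 | step 1 | N,N-diethylprop-1-yn-1-amine | CCN(CC)C#CC
F5 | step 1 | dimethyl trans-4-(diethylamino)-1,3-dimethylcyclobut-3-ene-1,2-dicarboxylate (racemic; one enantiomer drawn) | COC(=O)[C@@]1(C)C(N(CC)CC)=C(C)[C@@H]1C(=O)OC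
F6 | step 1 | 1-phenylethylammonium salt of 4 (single amine enantiomer, whose configuration the SMILES omits) | COC(=O)[C@@]1(C)C=C(C)[C@@H]1C(=O)[O-].CC([NH3+])c1ccccc1
F7 | step 20 | west bicyclooctadiene C12 carbaldehyde | C/C=C(\C)[C@@H](O[Si](C)(C)C(C)(C)C)[C@@]1(C)[C@@H]2C(C)=CC(C)=C[C@]2(C)[C@@H]1C=O
F8 | step 20 | west bicyclooctadiene C12 ethynyl compound | C/C=C(\C)[C@@H](O[Si](C)(C)C(C)(C)C)[C@@]1(C)[C@@H]2C(C)=CC(C)=C[C@]2(C)[C@@H]1C#C
F9 | step 20 | west (E)-1-iodoprop-1-en-2-yl compound | C/C=C(\C)[C@@H](O[Si](C)(C)C(C)(C)C)[C@@]1(C)[C@@H]2C(C)=CC(C)=C[C@]2(C)[C@@H]1/C(C)=C/I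
F10 | step 20 | methyl (E)-2-hydroxy-2-methyl-4-(west bicyclooctadienyl)pent-3-enoate (C15 epimers) | C/C=C(\C)[C@@H](O[Si](C)(C)C(C)(C)C)[C@@]1(C)[C@@H]2C(C)=CC(C)=C[C@]2(C)[C@@H]1/C(C)=C/C(C)(O)C(=O)OC
F11 | step 20 | triethylsilyl ether of F10 | C/C=C(\C)[C@@H](O[Si](C)(C)C(C)(C)C)[C@@]1(C)[C@@H]2C(C)=CC(C)=C[C@]2(C)[C@@H]1/C(C)=C/C(C)(O[Si](CC)(CC)CC)C(=O)OC
F12 | step 20 | aldehyde from F11 | C/C=C(\C)[C@@H](O[Si](C)(C)C(C)(C)C)[C@@]1(C)[C@@H]2C(C)=CC(C)=C[C@]2(C)[C@@H]1/C(C)=C/C(C)(O[Si](CC)(CC)CC)C=O
F13 | step 20 | anti aldol adduct of F12 and 21 | C/C=C(\C)[C@@H](O[Si](C)(C)C(C)(C)C)[C@@]1(C)[C@@H]2C(C)=CC(C)=C[C@]2(C)[C@@H]1/C(C)=C/C(C)(O[Si](CC)(CC)CC)[C@@H](O)[C@@H](C)C(=O)[C@H](C)C(=O)N1[C@H](Cc2ccccc2)COC1=O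
F14 | step 20 | β-keto lactone from F13 | C/C=C(\C)[C@@H](O[Si](C)(C)C(C)(C)C)[C@@]1(C)[C@@H]2C(C)=CC(C)=C[C@]2(C)[C@@H]1/C(C)=C/C(C)(O[Si](CC)(CC)CC)[C@H]1OC(=O)C(C)C(=O)[C@@H]1C
F15 | step 17 | (E)-alkenylstannane from 28 | CCCC[Sn](CCCC)(CCCC)/C(C)=C/C(C)(O[Si](CC)(CC)CC)[C@@H](O)[C@@H](C)C(=O)[C@H](C)C(=O)N1[C@H](Cc2ccccc2)COC1=O
F16 | step 17 | (E)-alkenyl iodide from F15 | I/C(C)=C/C(C)(O[Si](CC)(CC)CC)[C@@H](O)[C@@H](C)C(=O)[C@H](C)C(=O)N1[C@H](Cc2ccccc2)COC1=O
F17 | step 17 | iodoalkenyl β-keto lactone from F16 | I/C(C)=C/C(C)(O[Si](CC)(CC)CC)[C@H]1OC(=O)C(C)C(=O)[C@@H]1C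
A1 | alternative 1 | east core with an (E)-propenyl group on C15 | C/C=C/[C@]1(C)[C@H]2OC(=O)[C@]1(C)C(=O)[C@@H]2C
A2 | alternative 1 | open-chain keto ester aldehyde (C16 aldehyde, C18 methyl ester, C20 ethyl ketone) | CCC(=O)[C@@](C)(C(=O)OC)[C@@](C)(C=O)/C=C/C
A3 | alternative 2 | west bicyclo[4.2.0]octadiene diester | COC(=O)[C@@]1(C)[C@@H]2C(C)=CC(C)=C[C@]2(C)[C@@H]1C(=O)OC
A4 | alternative 2 | mesitylene | Cc1cc(C)cc(C)c1
A5 | alternative 3 | east core with C14 as p-methoxybenzyl ether | COc1ccc(cc1)COC[C@]1(C)[C@H]2OC(=O)[C@]1(C)C(=O)[C@@H]2C
A6 | alternative 3 | γ-lactone with a C20 acyl imidazole on the C16 side chain | COc1ccc(cc1)COC[C@]1(C)[C@@H](OC(=O)C1C)[C@@H](C)C(=O)n1ccnc1
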